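(All runs were computed from invented constants, and the scatter is random.)

At early times substrate has two ways out, closing to ring or pairing to open dimer. In Friday's run ring, open dimer and side product already add up to 99.9% of the charge at 0.833 d, which leaves hardly any for substrate, and the open dimer then stays flat, from 11.0% to 10.7%. You can therefore take each share asked as the ring percent at 3.0 d.

| setting | Friday's | Sunday's | grey | amber | violet | ochre | teal |
|---|---|---|---|---|---|---|---|
| substrate | 0.049 M | 0.74 M | 0.060 M | 0.12 M | 0.25 M | 0.50 M | 1.0 M |
| remark | run made earlier | run made earlier |  |  |  |  |  |
| time |  |  | 3.0 d | 3.0 d | 3.0 d | 3.0 d | 3.0 d |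

- Friday's (time / d: ring / %, open dimer / %, side product / %): 0.833: 85.0, 11.0, 3.9; 1.67: 82.9, 11.2, 2.9; 2.50: 79.5, 11.3, 2.9; 3.00: 79.2, 10.7, 2.8
- Sunday's (time / d: ring / %, open dimer / %, side product / %): 0.833: 34.2, 57.6, 6.6; 1.67: 33.0, 56.8, 7.8; 2.50: 32.1, 56.9, 7.2; 3.00: 32.0, 57.2, 7.6

(standard deviation of a reading: 0.5 percentage points)

- share of ring in all that became ring or open dimer or side product or isomer of the product for grey, amber, violet, ochre, teal, in this order
- how the row runs (falls, then rises / hardly changes / rises all the way / falls all the way / rises, then falls)

- a species is counted by the substrate in it: one open dimer or side product counts as two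
- reactions considered so far: substrate -> ring; ring <-> isomer of the product; 2 substrate -> open dimer; substrate + ring -> side product
- "hardly changes" means that all values lie within two and a half points (for a concentration: within two and a half percent of the largest)

Your zero of the scale is the case where the two ways are equal. At any moment closing takes the fraction K/(K+c) of the substrate being used, where c is its concentration. Averaged over the fall from the charge, that gives ln(1+a)/a, with a the charge over K, and with the side product left aside the open dimer takes the rest. Solved approximately for Friday's mean open dimer reading of 11.0%, this gives 0.189 M for K, the balance concentration: the substrate concentration at which closing and pairing use substrate equally fast (the effective molarity, counted by substrate used). For Sunday's run it then gives 59.3% open dimer, and the reading is 57.2%.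

Not all that closes stays ring. Ring at 3.00 d over the closing fraction is 89.1% in Friday's run and 78.7% in Sunday's, less at the higher charge. With Friday's figure you get 77.4% for grey, and with Sunday's 27.3% for teal, so you expect a fall all the way.

The forecast gives 77%, 67%, 53%, 39% and 26%, 1.3 percentage points under your teal, with the shape falls all the way, and says “The row falls throughout”.

The flasks give 76.8%, 66.8%, 53.1%, 39.1% and 26.7%: the row falls all the way.

    substrate → ring (k = 0.420 /h)
    ring ⇌ isomer of the product (K = 2.30, k = 0.00130 /h)
    2 substrate → open dimer (k = 1.10 /M/h)
    substrate + ring → side product (k = 0.310 /M/h)

At the start of grey, closing uses substrate 3.2 times as fast as pairing; grey is charged at 0.317 of the balance concentration and holds 12.9% open dimer at 3.00 d. Teal, charged at 5.29 times the balance concentration, where the closing fraction reckons 34.8%, holds 63.5% open dimer at 3.00 d.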